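## Retrosynthetic overview

- The target is reached by a late C7-prenylation of an enolised β-diketone, placed anti to the C5 prenyl group. The C5 quaternary centre comes from a Pd-mediated O-to-C prenyl transfer that dearomatises an aryl prenyl ether.
- That prenyl ether first masks the para oxygen, so the dihydrofuran can only close onto the oxygen next to the acyl-bearing carbon (Mitsunobu closure, inversion at C2).
- Key C–C bond (C3–C3a): the free ring carbon of the acylphloroglucinol, innately nucleophilic, is brominated. The C–Br carbon is the enol form of a 2-bromo-1,3-diketone, an enolonium-type equivalent. It is joined to the terminal vinyl carbon of (S)-linalool, itself a π-nucleophile, carried as a 1,2-bis(boronate) (enantioselective diboration, cross-coupling, oxidation in one pot).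
- Stereocentres: the tertiary carbinol comes from (S)-linalool, C2 from the diboration catalyst, C5 from the chiral Pd catalyst, C7 from 1,3-induction by C5.
- Ring order: the carbocycle is the purchased phloroglucinol; the dihydrofuran ring is closed in step 5; the carbocycle is dearomatised in steps 6 and 7.

Assumption: (S)-(+)-linalool of high enantiomeric purity is purchased, and the ligand antipodes named in steps 3 and 6 are taken to give the stated sense of induction (the mirror-image ligand is used if the sense proves opposite).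

## Route

Step 1
Reactants: 1 2-methylbenzene-1,3,5-triol (2-methylphloroglucinol); 2 2-methylpropanoyl chloride (isobutyryl chloride)
Product: 3 2-methyl-1-(2,4,6-trihydroxy-3-methylphenyl)propan-1-one
Conditions: AlCl3 (3.5 equiv), PhNO2, 60 °C; then cold aq HCl
Reagents that add atoms: 2 2-methylpropanoyl chloride, CC(C)C(Cl)=O
Why: Friedel–Crafts C-acylation of the highly activated ring at one of its two equivalent free positions stops after one acyl group because the ketone deactivates the ring; no stereocentre is formed.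

Step 2
Reactants: 3 2-methyl-1-(2,4,6-trihydroxy-3-methylphenyl)propan-1-one; 4 N-bromosuccinimide
Product: 5 1-(3-bromo-2,4,6-trihydroxy-5-methylphenyl)-2-methylpropan-1-one
Conditions: NBS (1.0 equiv), MeCN, 0 °C, dark
Reagents that add atoms: 4 N-bromosuccinimide, O=C1CCC(=O)N1Br
Why: Electrophilic aromatic bromination at the only remaining ring C–H turns this innately nucleophilic enol carbon into the C–Br carbon of a 2-bromo-1,3-diketone enol, an enolonium-type electrophile for step 3; no stereocentre is formed.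

Step 3
Reactants: 5 1-(3-bromo-2,4,6-trihydroxy-5-methylphenyl)-2-methylpropan-1-one; 6 (S)-linalool; 7 bis(pinacolato)diboron; 8 trimethylamine N-oxide
Product: 11 1-{3-[(2R,3S)-2,3-dihydroxy-3,7-dimethyloct-6-en-1-yl]-2,4,6-trihydroxy-5-methylphenyl}-2-methylpropan-1-one, via linalool 1,2-bis(boronate) 9 (not isolated), via aryl-coupled secondary boronate 10 (not isolated)
Conditions: 6, 7, Pt(dba)3 (2 mol %), (R,R)-TADDOL-derived phenylphosphonite (3,5-diisopropylphenyl groups, 2.4 mol %), THF, 60 °C; then 5, Pd(OAc)2 (3 mol %), RuPhos (3 mol %), aq KOH, THF/H2O, 70 °C, degassed; then AcOH to pH 7–8, Me3NO·2H2O, 50 °C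
Reagents that add atoms: 7 bis(pinacolato)diboron, CC1(C)OB(OC1(C)C)B1OC(C)(C)C(C)(C)O1 (boron stays only in 9 and 10); 8 trimethylamine N-oxide, C[N+](C)(C)[O-]
Why: Pt-catalysed enantioselective 1,2-diboration reacts only at the monosubstituted vinyl group and sets C2 of the side chain under catalyst control (the adjacent carbinol, differing only in methyl versus alkyl, gives no useful bias), the primary C–B bond then undergoes B-alkyl Suzuki–Miyaura coupling with the polarity-inverted bromo-enol carbon of 5, and amine-oxide oxidation turns the secondary C–B bond into C–OH with retention without Dakin or alkene oxidation, while C3 is carried unchanged from 6.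

Step 4
Reactants: 11 1-{3-[(2R,3S)-2,3-dihydroxy-3,7-dimethyloct-6-en-1-yl]-2,4,6-trihydroxy-5-methylphenyl}-2-methylpropan-1-one; 12 1-bromo-3-methylbut-2-ene (prenyl bromide)
Product: 13 1-{3-[(2R,3S)-2,3-dihydroxy-3,7-dimethyloct-6-en-1-yl]-2,6-dihydroxy-5-methyl-4-(3-methylbut-2-en-1-yloxy)phenyl}-2-methylpropan-1-one
Conditions: prenyl bromide (1.05 equiv), K2CO3 (1.1 equiv), acetone, rt
Reagents that add atoms: 12 1-bromo-3-methylbut-2-ene, CC(C)=CCBr
Why: Williamson O-alkylation takes the most acidic, non-chelated phenol (para to the acyl group; both ortho OH groups are hydrogen-bonded to the ketone), which masks that oxygen and stores the prenyl group needed in step 6; no stereocentre is formed.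

Step 5
Reactants: 13 1-{3-[(2R,3S)-2,3-dihydroxy-3,7-dimethyloct-6-en-1-yl]-2,6-dihydroxy-5-methyl-4-(3-methylbut-2-en-1-yloxy)phenyl}-2-methylpropan-1-one
Product: 14 1-[(2S)-6-hydroxy-2-[(2S)-2-hydroxy-6-methylhept-5-en-2-yl]-5-methyl-4-(3-methylbut-2-en-1-yloxy)-2,3-dihydro-1-benzofuran-7-yl]-2-methylpropan-1-one
Conditions: PPh3 (1.3 equiv), DIAD (1.3 equiv), THF, 0 °C to rt
Reagents that add atoms: none
Why: Intramolecular Mitsunobu etherification, in which the only free phenol next to the side chain displaces the activated secondary alcohol 5-exo-tet with inversion (2R to 2S) while the tertiary alcohol cannot be activated, as in the closure of related 2-(hydroxyalkyl)phenol diols to hydroxyisopropyl dihydrobenzofurans.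

Step 6
Reactants: 14 1-[(2S)-6-hydroxy-2-[(2S)-2-hydroxy-6-methylhept-5-en-2-yl]-5-methyl-4-(3-methylbut-2-en-1-yloxy)-2,3-dihydro-1-benzofuran-7-yl]-2-methylpropan-1-one
Product: 15 (2S,5R)-6-hydroxy-2-[(2S)-2-hydroxy-6-methylhept-5-en-2-yl]-5-methyl-5-(3-methylbut-2-en-1-yl)-7-(2-methylpropanoyl)-2,3-dihydro-1-benzofuran-4(5H)-one
Conditions: Pd2(dba)3·CHCl3 (2.5 mol %), (S,S)-DACH-phenyl Trost ligand (7.5 mol %), THF, 50 °C, degassed
Reagents that add atoms: none
Why: Proposed new method: zerovalent palladium ionises the aryl prenyl ether (the acyl-stabilised phenoxide is a carboxylate-like leaving group) to a ligand-bound π-prenyl cation and phenoxide ion pair, which recombines irreversibly through the unsubstituted prenyl terminus at the methyl-bearing ortho carbon (O-attack is reversible and the other ortho carbon is the hindered ring fusion), so the chiral ligand sets the quaternary C5 centre; the closest known reactions are the Pd-catalysed O-to-C allyl migration of allyl aryl and allyl enol ethers (Tsuji–Trost type) and the Pd-catalysed asymmetric allylic dearomatisation of naphthols and substituted phenols.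

Step 7
Reactants: 15 (2S,5R)-6-hydroxy-2-[(2S)-2-hydroxy-6-methylhept-5-en-2-yl]-5-methyl-5-(3-methylbut-2-en-1-yl)-7-(2-methylpropanoyl)-2,3-dihydro-1-benzofuran-4(5H)-one; 12 1-bromo-3-methylbut-2-ene (prenyl bromide)
Product: 16 (2S,5S,7S)-2-[(2S)-2-hydroxy-6-methylhept-5-en-2-yl]-5-methyl-5,7-bis(3-methylbut-2-en-1-yl)-7-(2-methylpropanoyl)-2,3-dihydro-1-benzofuran-4,6(5H,7H)-dione (CNP0250451.1)
Conditions: prenyl bromide (1.3 equiv), Pd(PPh3)4 (5 mol %), Cs2CO3 (1.5 equiv), THF, 0 °C to rt
Reagents that add atoms: 12 1-bromo-3-methylbut-2-ene, CC(C)=CCBr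
Why: Tsuji–Trost C-prenylation of the enolised β-diketone, in which the vinylogous ester locks the other dione so C7 is the nucleophilic carbon, any O-prenyl enol ether re-ionises under zerovalent palladium and funnels to the C-alkylated product, and the π-prenyl unit attacks anti to the C5 prenyl group (syn to the smaller methyl) to give the 5,7-trans-diprenyl 7S centre.

## Compound list

1 | 2-methylbenzene-1,3,5-triol | Cc1c(O)cc(O)cc1O | starting material
2 | 2-methylpropanoyl chloride | CC(C)C(Cl)=O | starting material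
3 | 2-methyl-1-(2,4,6-trihydroxy-3-methylphenyl)propan-1-one | CC(C)C(=O)c1c(O)cc(O)c(C)c1O | intermediate
4 | N-bromosuccinimide | O=C1CCC(=O)N1Br | starting material
5 | 1-(3-bromo-2,4,6-trihydroxy-5-methylphenyl)-2-methylpropan-1-one | CC(C)C(=O)c1c(O)c(Br)c(O)c(C)c1O | intermediate
6 | (S)-linalool, (3S)-3,7-dimethylocta-1,6-dien-3-ol | CC(C)=CCC[C@](C)(O)C=C | starting material
7 | bis(pinacolato)diboron | CC1(C)OB(OC1(C)C)B1OC(C)(C)C(C)(C)O1 | starting material
8 | trimethylamine N-oxide | C[N+](C)(C)[O-] | starting material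
9 | (2R,3S)-3,7-dimethyl-1,2-bis(4,4,5,5-tetramethyl-1,3,2-dioxaborolan-2-yl)oct-6-en-3-ol | CC(C)=CCC[C@](C)(O)[C@H](B1OC(C)(C)C(C)(C)O1)CB1OC(C)(C)C(C)(C)O1 | intermediate
10 | 1-{2,4,6-trihydroxy-3-[(2R,3S)-3-hydroxy-3,7-dimethyl-2-(4,4,5,5-tetramethyl-1,3,2-dioxaborolan-2-yl)oct-6-en-1-yl]-5-methylphenyl}-2-methylpropan-1-one | CC(C)=CCC[C@](C)(O)[C@H](B1OC(C)(C)C(C)(C)O1)Cc1c(O)c(C)c(O)c(C(=O)C(C)C)c1O | intermediate
11 | 1-{3-[(2R,3S)-2,3-dihydroxy-3,7-dimethyloct-6-en-1-yl]-2,4,6-trihydroxy-5-methylphenyl}-2-methylpropan-1-one | CC(C)=CCC[C@](C)(O)[C@H](O)Cc1c(O)c(C)c(O)c(C(=O)C(C)C)c1O | intermediate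
12 | 1-bromo-3-methylbut-2-ene | CC(C)=CCBr | starting material
13 | 1-{3-[(2R,3S)-2,3-dihydroxy-3,7-dimethyloct-6-en-1-yl]-2,6-dihydroxy-5-methyl-4-(3-methylbut-2-en-1-yloxy)phenyl}-2-methylpropan-1-one | CC(C)=CCC[C@](C)(O)[C@H](O)Cc1c(OCC=C(C)C)c(C)c(O)c(C(=O)C(C)C)c1O | intermediate
14 | 1-[(2S)-6-hydroxy-2-[(2S)-2-hydroxy-6-methylhept-5-en-2-yl]-5-methyl-4-(3-methylbut-2-en-1-yloxy)-2,3-dihydro-1-benzofuran-7-yl]-2-methylpropan-1-one | CC(C)=CCC[C@](C)(O)[C@@H]1Cc2c(O1)c(C(=O)C(C)C)c(O)c(C)c2OCC=C(C)C | intermediate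
15 | (2S,5R)-6-hydroxy-2-[(2S)-2-hydroxy-6-methylhept-5-en-2-yl]-5-methyl-5-(3-methylbut-2-en-1-yl)-7-(2-methylpropanoyl)-2,3-dihydro-1-benzofuran-4(5H)-one | CC(C)=CCC[C@](C)(O)[C@@H]1CC2=C(O1)C(C(=O)C(C)C)=C(O)[C@@](C)(CC=C(C)C)C2=O | intermediate
16 | (2S,5S,7S)-2-[(2S)-2-hydroxy-6-methylhept-5-en-2-yl]-5-methyl-5,7-bis(3-methylbut-2-en-1-yl)-7-(2-methylpropanoyl)-2,3-dihydro-1-benzofuran-4,6(5H,7H)-dione | CC(C)=CCC[C@](C)(O)[C@@H]1CC2=C(O1)[C@@](CC=C(C)C)(C(=O)C(C)C)C(=O)[C@@](C)(CC=C(C)C)C2=O | target

## Step count and risks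

Total step count: 7. Longest linear sequence: 7 steps (1 to 16).

The three steps most likely to fail are steps 3, 6 and 7.

**Step 3.** The aryl bromide is a very electron-rich tris-phenoxide under the coupling conditions, and the β-hydroxy secondary boronate 10 may eliminate to an alkene in hot aqueous base. The fallback sets out from 3 and comes back to the route at 14, bypassing steps 2 to 5. Nerol is epoxidised (Ti(OiPr)4, D-(−)-diisopropyl tartrate, tBuOOH, 4 Å sieves, CH2Cl2, −20 °C) to [(2R,3S)-3-methyl-3-(4-methylpent-3-en-1-yl)oxiran-2-yl]methanol F1. Oxidation (Dess–Martin periodinane, NaHCO3, CH2Cl2) gives (2S,3S)-3-methyl-3-(4-methylpent-3-en-1-yl)oxirane-2-carbaldehyde F2. In parallel 3 is O-prenylated at the para oxygen (12, K2CO3, acetone) to 1-[2,6-dihydroxy-3-methyl-4-(3-methylbut-2-en-1-yloxy)phenyl]-2-methylpropan-1-one F3. Reductive alkylation of F3 with F2 (Hantzsch ester, catalytic L-proline, CH2Cl2/EtOH; Knoevenagel condensation then conjugate reduction) gives 1-[2,6-dihydroxy-3-methyl-5-{[(2R,3S)-3-methyl-3-(4-methylpent-3-en-1-yl)oxiran-2-yl]methyl}-4-(3-methylbut-2-en-1-yloxy)phenyl]-2-methylpropan-1-one F4. Its free ortho phenoxide (K2CO3, MeOH) opens the epoxide 5-exo at C2 with inversion to give 14, both side-chain centres now coming from the Sharpless epoxidation.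

**Step 6.** Ionisation of a trisubstituted allyl aryl ether may be slow, and neither the site of recombination nor the ligand control at C5 has been shown on this ring. The fallback sets out from 14 and comes back at 16. Heating 14 in N,N-diethylaniline at 160 °C causes a para-Claisen rearrangement (a [3,3] shift to the blocked ortho carbon followed by a Cope shift). This carries the prenyl group, with its linear connectivity restored, to the acyl-bearing para carbon and gives (2S,7S)-6-hydroxy-2-[(2S)-2-hydroxy-6-methylhept-5-en-2-yl]-5-methyl-7-(3-methylbut-2-en-1-yl)-7-(2-methylpropanoyl)-2,3-dihydro-1-benzofuran-4(7H)-one F5 after chromatographic separation from its C7 epimer. C-prenylation of the 2-methyl-1,3-dione unit of F5 at C5 (12, K2CO3, acetone) then gives 16, again after separation of diastereomers. This fallback gives up catalyst control of the ring centres.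

**Step 7.** Building a quaternary carbon that carries an acyl group may be slow, and O-alkylation or attack at C3a may compete. The fallback sets out from 15 and comes back at 16. C-allylation with the smaller, faster-ionising allyl acetate (Pd(PPh3)4, Cs2CO3, THF) gives (2S,5S,7S)-2-[(2S)-2-hydroxy-6-methylhept-5-en-2-yl]-5-methyl-5-(3-methylbut-2-en-1-yl)-7-(2-methylpropanoyl)-7-(prop-2-en-1-yl)-2,3-dihydro-1-benzofuran-4,6(5H,7H)-dione F6. Cross-metathesis of F6 with excess 2-methyl-2-butene (second-generation Grubbs catalyst, CH2Cl2, 40 °C) converts the allyl group into prenyl and gives 16; the trisubstituted alkenes already present exchange only degenerately.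

Further compounds
F1 | step 3 | [(2R,3S)-3-methyl-3-(4-methylpent-3-en-1-yl)oxiran-2-yl]methanol | CC(C)=CCC[C@]1(C)O[C@@H]1CO
F2 | step 3 | (2S,3S)-3-methyl-3-(4-methylpent-3-en-1-yl)oxirane-2-carbaldehyde | CC(C)=CCC[C@]1(C)O[C@@H]1C=O
F3 | step 3 | 1-[2,6-dihydroxy-3-methyl-4-(3-methylbut-2-en-1-yloxy)phenyl]-2-methylpropan-1-one | CC(C)C(=O)c1c(O)cc(OCC=C(C)C)c(C)c1O
F4 | step 3 | 1-[2,6-dihydroxy-3-methyl-5-{[(2R,3S)-3-methyl-3-(4-methylpent-3-en-1-yl)oxiran-2-yl]methyl}-4-(3-methylbut-2-en-1-yloxy)phenyl]-2-methylpropan-1-one | CC(C)=CCC[C@]1(C)O[C@@H]1Cc1c(OCC=C(C)C)c(C)c(O)c(C(=O)C(C)C)c1O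
F5 | step 6 | (2S,7S)-6-hydroxy-2-[(2S)-2-hydroxy-6-methylhept-5-en-2-yl]-5-methyl-7-(3-methylbut-2-en-1-yl)-7-(2-methylpropanoyl)-2,3-dihydro-1-benzofuran-4(7H)-one | CC(C)=CCC[C@](C)(O)[C@@H]1CC2=C(O1)[C@@](CC=C(C)C)(C(=O)C(C)C)C(O)=C(C)C2=O
F6 | step 7 | (2S,5S,7S)-2-[(2S)-2-hydroxy-6-methylhept-5-en-2-yl]-5-methyl-5-(3-methylbut-2-en-1-yl)-7-(2-methylpropanoyl)-7-(prop-2-en-1-yl)-2,3-dihydro-1-benzofuran-4,6(5H,7H)-dione | CC(C)=CCC[C@](C)(O)[C@@H]1CC2=C(O1)[C@@](CC=C)(C(=O)C(C)C)C(=O)[C@@](C)(CC=C(C)C)C2=O
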